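**Plan**

- Cuts: the C14–C15 epoxide and the spiro lactone (C15–O, C13–C14) go first, then C1–C2 (ring A), C1=C13 (ring C), the C2–C3 ethylidene, C4–C5, C8–C17, C9–C11, and last the ring B bonds C5–C6 and C9–C10.
- Forward: ring B by a catalytic asymmetric [4+2] cycloaddition, elaborated on a cis-fused C1–O–C19 lactone; then the C5 spiro lactone and its ethylidene; ring C by Knoevenagel condensation; ring A by the vinylogous Michael addition; the spiro epoxy lactone last.
- Stereochemistry: C10 from the chiral copper catalyst; C9 and C5 by attack on the convex face of the cis-fused lactone; C8 by equilibration; C7 by equatorial hydride delivery; C1 thermodynamically in the key step; C13 by ligand-reinforced allylation; C14/C15 by dioxirane attack anti to C1.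
- Enabling feature: in ring A the C3=C4 alkene is conjugated to the C18 lactone carbonyl, so C2 is the γ-carbon of a lactone dienolate; C1 is β to the C12 ketone of ring C and C13 carries C16, so C1–C2 is a vinylogous Michael bond.

Key step: step 17

Convention: clerodane numbering; β is the face of ring B that carries C1 on C10 (later also C20 on C9, C19 on C5 and the C7 oxygen), α the face of H10.

Assumption: the (S,S)-copper catalyst of step 3 and the (R,R)-diphosphine of step 18 are taken to induce the sense drawn (the mirror-image ligand is used if the sense is opposite); the ethylidene lactone is drawn E, its geometry being lost in the dienolate.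

**Route**

Step 1
Reactants: 1 (E)-4-methoxypent-3-en-2-one
Product: 2 (E)-2-(tert-butyldimethylsilyloxy)-4-methoxypenta-1,3-diene
Conditions: TBSOTf, Et3N, Et2O, 0 °C
Reagents that add atoms: tert-butyldimethylsilyl triflate, CC(C)(C)[Si](C)(C)OS(=O)(=O)C(F)(F)F
Why: Soft enolisation and O-silylation of the methyl ketone (silyl dienol ether formation) at its only α'-position should give the 1-alkoxy-3-silyloxy diene.

Step 2
Reactants: 3 ethyl (E)-4-chloro-4-oxobut-2-enoate; 4 1,3-oxazolidin-2-one
Product: 5 ethyl (E)-4-oxo-4-(2-oxo-1,3-oxazolidin-3-yl)but-2-enoate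
Conditions: 4, n-BuLi, THF, −78 °C; then 3, −78 → 0 °C
Reagents that add atoms: none
Why: N-Acylation of the lithiated oxazolidinone by the acid chloride is the standard route to a chelating fumaroyl imide dienophile.

Step 3
Reactants: 2 silyloxy diene; 5 fumaroyl imide
Product: 6 ring B cycloadduct
Conditions: [Cu((S,S)-t-Bu-box)](SbF6)2 (10 mol %), CH2Cl2, −78 → −30 °C
Reagents that add atoms: none
Why: Chiral Lewis acid-catalysed Diels–Alder reaction of a two-point-bound acyl oxazolidinone: the nucleophilic CH2 terminus of the diene (C6) bonds to the imide β-carbon C5 and C9 to C10, the E dienophile gives the trans C5/C10 pair, and the ligand-shielded face fixes C10 (C9 is a mixture that is erased in step 4).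

Step 4
Reactants: 6 ring B cycloadduct
Product: 9 cis-fused enone lactone, via hydroxy ester 7 (not isolated), via silyl enol ether lactone 8 (not isolated)
Conditions: LiBH4, H2O (1 equiv), Et2O, 0 °C; then DBU, toluene, 80 °C; then 1 M HCl, THF, 25 °C
Reagents that add atoms: none
Why: Chemoselective borohydride reduction of the N-acyl oxazolidinone, base-mediated lactonisation with epimerisation of the ester-bearing C5 to the more stable cis-fused γ-lactone, and acid hydrolysis of the silyl enol ether with β-elimination of methanol should give the enone, the base treatment being finished before the enone (and with it an acidic H10) exists.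

Step 5
Reactants: 9 cis-fused enone lactone
Product: 10 allylated silyl enol ether
Conditions: allylmagnesium bromide, CuBr·SMe2, Me3SiCl, THF, −78 °C
Reagents that add atoms: allylmagnesium bromide, C=CC[Mg]Br; chlorotrimethylsilane, C[Si](C)(C)Cl
Why: Chlorosilane-accelerated conjugate addition of an allylcopper reagent to the β,β-disubstituted enone should deliver allyl to C9 on the convex α face, anti to the adjacent C10–C1 bond, and trap the enolate as a silyl enol ether that masks the C7 ketone.

Step 6
Reactants: 10 allylated silyl enol ether; 11 tert-butyl bromoacetate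
Product: 12 C5-alkylated lactone
Conditions: LiN(i-Pr)2, THF, −78 °C; then 11, −78 → −30 °C
Reagents that add atoms: none
Why: Alkylation of the ring-fusion lactone enolate from the α face (cis to H10, anti to the C9 methyl) is the only mode that keeps the γ-lactone cis-fused, so C5 should be fixed with C19 β and C4 α.

Step 7
Reactants: 12 C5-alkylated lactone
Product: 13 C8-methyl keto lactone
Conditions: Bu4N[Ph3SiF2], MeI, THF, 25 °C; then DBU (cat.), toluene, 60 °C
Reagents that add atoms: iodomethane, CI
Why: Fluoride-mediated enol silane alkylation methylates the regiodefined C7–C8 enolate, and base equilibration should then place the C8 methyl equatorial (β) in the chair that has C1 equatorial and only C19 and the C9 methyl axial.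

Step 8
Reactants: 13 C8-methyl keto lactone
Product: 14 7β-hydroxy lactone
Conditions: LiBH(s-Bu)3, THF, −78 °C; AcOH quench at −78 °C
Reagents that add atoms: none
Why: The bulky trialkylborohydride should attack the C7 ketone from the equatorial α side, the axial trajectory being blocked by the syn-axial C9 methyl and C19, to give the axial 7β-alcohol.

Step 9
Reactants: 14 7β-hydroxy lactone
Product: 16 spiro lactone diol, via triol ester 15 (not isolated)
Conditions: LiBH4, THF, 0 → 25 °C; then p-TsOH·H2O (cat.), toluene, 70 °C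
Reagents that add atoms: none
Why: LiBH4 reduces the γ-lactone but not the tert-butyl ester, and acid-catalysed lactonisation under equilibrating conditions is expected to settle on the five-membered spiro lactone C19–O–C18 rather than the δ-lactones available to the C1 or C7 hydroxyl.

Step 10
Reactants: 16 spiro lactone diol
Product: 17 C1 silyl ether
Conditions: TBSCl, imidazole, DMF, 0 °C
Reagents that add atoms: tert-butyldimethylsilyl chloride, CC(C)(C)[Si](C)(C)Cl
Why: Silylation should select the primary C1 hydroxyl over the axial secondary C7 hydroxyl, which is flanked by the C8 methyl and syn-axial to C19 and C20.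

Step 11
Reactants: 17 C1 silyl ether; 18 acetaldehyde
Product: 19 aldol adduct
Conditions: LiN(i-Pr)2 (2.2 equiv), THF, −78 °C; then 18
Reagents that add atoms: none
Why: Aldol addition of the lactone enolate (C4) to acetaldehyde, the C7 hydroxyl riding as its lithium alkoxide, creates two centres that are removed in step 12.

Step 12
Reactants: 19 aldol adduct
Product: 21 ethylidene lactone acetate, via diacetate 20 (not isolated)
Conditions: Ac2O, Et3N, DMAP (cat.), CH2Cl2, 25 °C; then DBU, 40 °C
Reagents that add atoms: acetic anhydride, CC(=O)OC(C)=O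
Why: Acetylation installs the C7 acetate of the target and activates the aldol hydroxyl, and E1cB elimination should then give the α-ethylidene lactone.

Step 13
Reactants: 21 ethylidene lactone acetate
Product: 22 C12 aldehyde
Conditions: K2OsO4·2H2O (2 mol %), NaIO4, 2,6-lutidine, dioxane/H2O, 25 °C
Reagents that add atoms: sodium periodate, [Na+].[O-]I(=O)(=O)=O
Why: Lemieux–Johnson cleavage should take the terminal allyl alkene much faster than the electron-poor trisubstituted ethylidene lactone.

Step 14
Reactants: 22 C12 aldehyde; 23 tert-butyl diazoacetate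
Product: 24 β-keto tert-butyl ester
Conditions: SnCl2 (10 mol %), CH2Cl2, 25 °C
Reagents that add atoms: none
Why: Roskamp homologation (Lewis acid-catalysed addition of the diazo ester, 1,2-hydride shift, loss of N2) should give the C11–C12–C13–C16 β-keto ester directly.

Step 15
Reactants: 24 β-keto tert-butyl ester
Product: 25 C1 alcohol
Conditions: HF·pyridine, pyridine, THF, 0 → 25 °C
Reagents that add atoms: none
Why: Buffered fluoride desilylation should free the primary alcohol without touching the acetate, the lactone or the β-keto ester.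

Step 16
Reactants: 25 C1 alcohol
Product: 27 key-step precursor, via keto aldehyde 26 (not isolated)
Conditions: SO3·pyridine, DMSO, i-Pr2NEt, CH2Cl2, 0 °C; then ethylenediammonium diacetate (10 mol %), 4 Å MS, 25 °C
Reagents that add atoms: none
Why: Parikh–Doering oxidation followed by intramolecular Knoevenagel condensation of C13 with the C1 aldehyde should close ring C as the alkylidene β-keto ester, trans-fused because C11 is α and C1 β, in a buffered medium too weakly basic to deprotonate the ethylidene lactone.

Step 17
Reactants: 27 key-step precursor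
Product: 28 tetracyclic enol β-keto ester
Conditions: DBU (1.0 equiv), MeCN, 25 → 50 °C
Reagents that add atoms: none
Why: DBU removes a γ-proton (C2 methyl) from the α-ethylidene lactone, and the dienolate adds through its γ-carbon to C1 of the alkylidene β-keto ester, which is activated by the C12 ketone and the C16 ester, to give the hydrogen-bonded enol of the β-keto ester. The closest known reaction type is the intramolecular γ-selective vinylogous Michael addition of an alkylidene lactone dienolate to an alkylidene 1,3-dicarbonyl compound. Ring A (C1, C2, C3, C4, C5, C10) closes in a 6-exo-trig mode, donor (C4 on C5) and acceptor (C1 on C10) sitting equatorially on adjacent ring B carbons. The one new stereocentre, C1, is under thermodynamic control: the adduct is a stabilised β-keto ester enol(ate), the addition is reversible, and the isomer with H1 β (trans to H10, ring A trans-fused to rings B and C) is the sink while the cis-fused epimer reverts by retro-Michael reaction. The step needs γ- over α-attack of the dienolate and 1,4- over 1,2-addition, and the tether secures both, since α-attack would give a cyclobutane and attack at C12 an eight-membered ring. The competing reversible removal of the vinylogous H10 of the enone ester is non-productive and should be drained by the same sink.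

Step 18
Reactants: 28 tetracyclic enol β-keto ester; 29 allyl acetate
Product: 30 13β-allyl β-keto ester
Conditions: [Pd(η3-C3H5)Cl]2 (1 mol %), (R,R)-N,N'-(cyclohexane-1,2-diyl)bis[2-(diphenylphosphino)benzamide] (2.5 mol %), tetramethylguanidine, toluene, 0 °C
Reagents that add atoms: none
Why: Tsuji–Trost asymmetric allylic alkylation of the cyclic β-keto ester enolate: on its α face C13 is screened by the peri C2 methylene and the syn-axial H10, H11 and H2, on its β face only by H1, so the bulky ligated π-allyl cation is expected to enter from the β side (C14 equatorial, C16 axial), and the ligand enantiomer is chosen to reinforce this bias.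

Step 19
Reactants: 30 13β-allyl β-keto ester
Product: 31 C15 aldehyde
Conditions: K2OsO4·2H2O (2 mol %), NaIO4, 2,6-lutidine, dioxane/H2O, 25 °C
Reagents that add atoms: sodium periodate, [Na+].[O-]I(=O)(=O)=O
Why: Lemieux–Johnson cleavage should select the terminal alkene, the C3=C4 alkene being trisubstituted, hindered and conjugated to the lactone.

Step 20
Reactants: 31 C15 aldehyde
Product: 34 spiro enol lactone, via aldehyde acid 32 (not isolated), via hydroxylactone 33 (not isolated)
Conditions: CF3CO2H, CH2Cl2, 0 °C; evaporate; then MsCl, Et3N, CH2Cl2, −20 → 25 °C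
Reagents that add atoms: none
Why: Acidolysis of the tert-butyl ester gives a γ-aldehydo acid that should close at once to the pseudo-acid (so the β-keto acid does not decarboxylate), and sulfonylation of the lactol hydroxyl with base-induced elimination (lactol dehydration) should give the enol lactone, whose quaternary α-carbon excludes isomerisation to a conjugated butenolide.

Step 21
Reactants: 34 spiro enol lactone
Product: 35 CNP0308057.1
Conditions: dimethyldioxirane (acetone solution), CH2Cl2, −20 → 0 °C
Reagents that add atoms: dimethyldioxirane, CC1(C)OO1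
Why: Neutral dioxirane epoxidation of the electron-rich enol lactone alkene (the C3=C4 enoate is inert) should occur on the face of the five-membered ring turned toward the flat C12 carbonyl and away from C1 and its peri C2 methylene, which is the C14/C15 configuration of the target.

**Compound list**

1 | (E)-4-methoxypent-3-en-2-one | CO/C(C)=C/C(C)=O | starting material
2 | (E)-2-(tert-butyldimethylsilyloxy)-4-methoxypenta-1,3-diene | CO/C(C)=C/C(=C)O[Si](C)(C)C(C)(C)C | intermediate
3 | ethyl (E)-4-chloro-4-oxobut-2-enoate | CCOC(=O)/C=C/C(Cl)=O | starting material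
4 | 1,3-oxazolidin-2-one | O=C1NCCO1 | starting material
5 | ethyl (E)-4-oxo-4-(2-oxo-1,3-oxazolidin-3-yl)but-2-enoate | CCOC(=O)/C=C/C(=O)N1CCOC1=O | intermediate
6 | ring B cycloadduct: cyclohexene with C7 OTBS enol ether (C7=C8), C9(OMe)(Me) (both epimers), 10β-(2-oxo-oxazolidine-3-carbonyl), 5α-CO2Et | CC(C)(C)[Si](C)(C)OC1C[C@@H](C(=O)OCC)[C@H](C(=O)N2CCOC2=O)C(C)(OC)C=1 | intermediate
7 | hydroxy ester: as 6 with 10β-CH2OH (C1) in place of the imide | CC(C)(C)[Si](C)(C)OC1C[C@@H](C(=O)OCC)[C@H](CO)C(C)(OC)C=1 | intermediate
8 | cis-fused γ-lactone C19(=O)–O–C1 (β on C5 and C10) with C7 OTBS enol ether and C9(OMe)(Me) | CC(C)(C)[Si](C)(C)OC1C[C@@H]2C(=O)OC[C@@H]2C(C)(OC)C=1 | intermediate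
9 | cis-4-methyl-3,3a,7,7a-tetrahydro-2-benzofuran-1,6-dione (C7 ketone, C8=C9, C1–O–C19 lactone β) | O=C1C[C@@H]2C(=O)OC[C@@H]2C(C)=C1 | intermediate
10 | 9α-allyl-9β-methyl C7 trimethylsilyl enol ether (C7=C8) of the cis-lactone | C[Si](C)(C)OC1C[C@@H]2C(=O)OC[C@@H]2[C@@](C)(CC=C)C=1 | intermediate
11 | tert-butyl bromoacetate | CC(C)(C)OC(=O)CBr | starting material
12 | as 10 with 5α-CH2CO2tBu (C4–C18) on the ring-fusion carbon C5 | C[Si](C)(C)OC1C[C@]2(CC(=O)OC(C)(C)C)C(=O)OC[C@@H]2[C@@](C)(CC=C)C=1 | intermediate
13 | keto lactone: C7 ketone, 8β-Me, 9β-Me, 9α-allyl, 5α-CH2CO2tBu, cis C1–O–C19 lactone | O=C1C[C@]2(CC(=O)OC(C)(C)C)C(=O)OC[C@@H]2[C@@](C)(CC=C)[C@@H]1C | intermediate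
14 | 7β-hydroxy (axial) analogue of 13 | O[C@@H]1C[C@]2(CC(=O)OC(C)(C)C)C(=O)OC[C@@H]2[C@@](C)(CC=C)[C@@H]1C | intermediate
15 | triol tert-butyl ester: 7β-OH, 5β-CH2OH (C19), 10β-CH2OH (C1), 5α-CH2CO2tBu | O[C@@H]1C[C@@](CO)(CC(=O)OC(C)(C)C)[C@H](CO)[C@@](C)(CC=C)[C@@H]1C | intermediate
16 | spiro lactone diol: C5-spiro γ-lactone (C19H2–O–C18(=O)–C4H2), 7β-OH, 10β-CH2OH, 8β-Me, 9β-Me, 9α-allyl | O[C@@H]1C[C@]2(COC(=O)C2)[C@H](CO)[C@@](C)(CC=C)[C@@H]1C | intermediate
17 | C1 O-TBS ether of 16 | O[C@@H]1C[C@]2(COC(=O)C2)[C@H](CO[Si](C)(C)C(C)(C)C)[C@@](C)(CC=C)[C@@H]1C | intermediate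
18 | acetaldehyde | CC=O | starting material
19 | aldol adduct of 17: 4-(1-hydroxyethyl) lactone (mixture at C4 and the carbinol carbon) | O[C@@H]1C[C@]2(COC(=O)C2C(C)O)[C@H](CO[Si](C)(C)C(C)(C)C)[C@@](C)(CC=C)[C@@H]1C | intermediate
20 | diacetate of 19 (7β-OAc and side-chain OAc) | CC(=O)O[C@@H]1C[C@]2(COC(=O)C2C(C)OC(C)=O)[C@H](CO[Si](C)(C)C(C)(C)C)[C@@](C)(CC=C)[C@@H]1C | intermediate
21 | 7β-acetoxy (E)-4-ethylidene spiro lactone with 9α-allyl and 10β-CH2OTBS | CC(=O)O[C@@H]1C[C@]2(COC(=O)/C2=C/C)[C@H](CO[Si](C)(C)C(C)(C)C)[C@@](C)(CC=C)[C@@H]1C | intermediate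
22 | C12 aldehyde: 9α-CH2CHO analogue of 21 | CC(=O)O[C@@H]1C[C@]2(COC(=O)/C2=C/C)[C@H](CO[Si](C)(C)C(C)(C)C)[C@@](C)(CC=O)[C@@H]1C | intermediate
23 | tert-butyl diazoacetate | CC(C)(C)OC(=O)C=[N+]=[N-] | starting material
24 | β-keto ester: 9α-CH2C(=O)CH2CO2tBu (C11–C12–C13–C16) | CC(=O)O[C@@H]1C[C@]2(COC(=O)/C2=C/C)[C@H](CO[Si](C)(C)C(C)(C)C)[C@@](C)(CC(=O)CC(=O)OC(C)(C)C)[C@@H]1C | intermediate
25 | C1 alcohol (10β-CH2OH) of 24 | CC(=O)O[C@@H]1C[C@]2(COC(=O)/C2=C/C)[C@H](CO)[C@@](C)(CC(=O)CC(=O)OC(C)(C)C)[C@@H]1C | intermediate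
26 | C1 aldehyde (10β-CHO) of 24 | CC(=O)O[C@@H]1C[C@]2(COC(=O)/C2=C/C)[C@H](C=O)[C@@](C)(CC(=O)CC(=O)OC(C)(C)C)[C@@H]1C | intermediate
27 | key-step precursor: trans-fused B/C enone tert-butyl ester (C1=C13, C12 ketone, C16 ester) with the C5-spiro (E)-α-ethylidene lactone, 7β-OAc, 8β-Me, 9β-Me, 10α-H | CC(=O)O[C@@H]1C[C@]2(COC(=O)/C2=C/C)[C@@H]3C=C(C(=O)OC(C)(C)C)C(=O)C[C@@]3(C)[C@@H]1C | intermediate
28 | key-step product: tetracyclic enol of the β-keto tert-butyl ester (C12 OH, C12=C13), ring A closed at C1–C2, C3=C4, 1β-H, 10α-H | CC(=O)O[C@@H]1C[C@@]23COC(=O)C2=CC[C@@H]2[C@@H]3[C@@](C)(CC(O)=C2C(=O)OC(C)(C)C)[C@@H]1C | intermediate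
29 | allyl acetate | C=CCOC(C)=O | starting material
30 | 13β-allyl β-keto tert-butyl ester (C16 α, axial) | CC(=O)O[C@@H]1C[C@@]23COC(=O)C2=CC[C@@H]2[C@@H]3[C@@](C)(CC(=O)[C@]2(CC=C)C(=O)OC(C)(C)C)[C@@H]1C | intermediate
31 | 13β-(2-oxoethyl) β-keto tert-butyl ester (C15 aldehyde) | CC(=O)O[C@@H]1C[C@@]23COC(=O)C2=CC[C@@H]2[C@@H]3[C@@](C)(CC(=O)[C@]2(CC=O)C(=O)OC(C)(C)C)[C@@H]1C | intermediate
32 | aldehyde acid (C16 CO2H, C15 CHO) | CC(=O)O[C@@H]1C[C@@]23COC(=O)C2=CC[C@@H]2[C@@H]3[C@@](C)(CC(=O)[C@]2(CC=O)C(=O)O)[C@@H]1C | intermediate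
33 | C15-hydroxy spiro γ-lactone (pseudo-acid, both C15 epimers) | CC(=O)O[C@@H]1C[C@@]23COC(=O)C2=CC[C@@H]2[C@@H]3[C@@](C)(CC(=O)[C@]23C(=O)OC(O)C3)[C@@H]1C | intermediate
34 | spiro enol lactone (C14=C15, furan-2(3H)-one on C13) | CC(=O)O[C@@H]1C[C@@]23COC(=O)C2=CC[C@@H]2[C@@H]3[C@@](C)(CC(=O)[C@]23C(=O)OC=C3)[C@@H]1C | intermediate
35 | CNP0308057.1 | CC(=O)O[C@@H]1C[C@@]23COC(=O)C2=CC[C@@H]2[C@@H]3[C@@](C)(CC(=O)[C@]23C(=O)O[C@H]2O[C@H]23)[C@@H]1C | target

**Step count and risks**

Total step count: 21. Longest linear sequence: 20 steps (step 1 or step 2, then steps 3–21).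

Steps most likely to fail:

1. Step 18, poor facial selectivity at C13. Attack on the α face is the stereoelectronically favoured axial attack and may compete with, or override, the steric and ligand bias for the β face. Fallback: auxiliary control through a chiral enamine. Starting from 28, condensation with tert-butyl L-valinate (BF3·OEt2 cat., toluene, reflux with water removal) should give the enamino ester F1. Deprotonation with LiN(i-Pr)2 at −78 °C and reaction with allyl bromide should give the C13-allylated imine F2; the auxiliary antipode and the solvent (toluene or THF/HMPA, which reverse the face in this chemistry) are chosen for β attack. Hydrolysis with aqueous AcOH/NaOAc returns the route at 30.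

2. Step 17, erosion of the ring fusion or a stalled equilibrium. Reversible removal of the vinylogous H10 of the enone ester can epimerise C10 before ring closure, and the cis-fused C1 epimer may not drain fully. Fallback: a base-free, kinetically controlled closure. Starting from 27, TBSOTf and Et3N in CH2Cl2 at −78 °C should silylate the unhindered ethylidene γ-position to give the 2-silyloxy-3-vinyl-4,5-dihydrofuran (silyl ketene acetal) F3. Under catalytic TBSOTf this should undergo an intramolecular vinylogous Mukaiyama–Michael addition through a chair-like transition state to the silyl enol ether F4. HF·pyridine returns the route at 28.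

3. Step 3, loss of enantio- or regiocontrol, or Lewis acid-induced desilylation of the diene before cycloaddition. Fallback: auxiliary instead of catalyst control. Starting from 3, acylation of lithiated 4-benzyl-1,3-oxazolidin-2-one (the enantiomer that delivers the C10 configuration of 6) gives the fumaroyl imide F5. Its Et2AlCl-promoted Diels–Alder reaction with 2 in CH2Cl2 at −78 °C should give the cycloadduct F6 through the chelated s-cis imide. LiBH4 cleavage of the auxiliary returns the route at 7, inside step 4.

Further compounds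
F1 | step 18 | enamino ester of 28 with tert-butyl L-valinate (C12 N-substituted, C12=C13) | CC(=O)O[C@@H]1C[C@@]23COC(=O)C2=CC[C@@H]2[C@@H]3[C@@](C)(CC(N[C@@H](C(C)C)C(=O)OC(C)(C)C)=C2C(=O)OC(C)(C)C)[C@@H]1C
F2 | step 18 | 13β-allyl C12 imine of tert-butyl L-valinate | CC(=O)O[C@@H]1C[C@@]23COC(=O)C2=CC[C@@H]2[C@@H]3[C@@](C)(CC(=N[C@@H](C(C)C)C(=O)OC(C)(C)C)[C@]2(CC=C)C(=O)OC(C)(C)C)[C@@H]1C
F3 | step 17 | silyl ketene acetal of 27 (C18 OTBS, C18=C4, C3=C2 vinyl) | CC(=O)O[C@@H]1C[C@]2(COC(O[Si](C)(C)C(C)(C)C)=C2C=C)[C@@H]3C=C(C(=O)OC(C)(C)C)C(=O)C[C@@]3(C)[C@@H]1C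
F4 | step 17 | C12 O-TBS enol ether of 28 | CC(=O)O[C@@H]1C[C@@]23COC(=O)C2=CC[C@@H]2[C@@H]3[C@@](C)(CC(O[Si](C)(C)C(C)(C)C)=C2C(=O)OC(C)(C)C)[C@@H]1C
F5 | step 3 | ethyl (E)-4-(4-benzyl-2-oxo-1,3-oxazolidin-3-yl)-4-oxobut-2-enoate (one enantiomer; the SMILES of F5 and F6 omit the configuration of the auxiliary) | CCOC(=O)/C=C/C(=O)N1C(Cc2ccccc2)COC1=O
F6 | step 3 | cycloadduct as 6 carrying the 4-benzyl oxazolidinone | CC(C)(C)[Si](C)(C)OC1C[C@@H](C(=O)OCC)[C@H](C(=O)N2C(Cc3ccccc3)COC2=O)C(C)(OC)C=1
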